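A share of the charge cannot pass 100%, so the late rise of side product in birch, the flask asked about, cannot run straight for ever: it has to bend.

| flask | substrate | partner | remark | time |
|---|---|---|---|---|
| birch | 0.30 M (fed, over 20 min) | 0.30 M | the very flask that is asked about, followed so far |  |
| maple | 0.45 M (fed, over 20 min) | 0.30 M | run made earlier |  |
| flask | 0.30 M (fed, over 20 min) | 0.300 M |  | 20 h |

| run | time / h | side product / % | intermediate B / % | target / % | intermediate A / % | substrate / % |
|---|---|---|---|---|---|---|
| birch | 0.500 | 17.3 | 0.8 | 22.7 | 12.8 | 45.3 |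
| birch | 1.50 | 42.7 | 7.0 | 30.4 | 17.1 | 3.4 |
| birch | 3.00 | 47.0 | 9.5 | 30.4 | 13.5 | 1.3 |
| birch | 4.00 | 47.8 | 8.0 | 28.6 | 13.0 | 0.8 |
| birch | 6.00 | 50.8 | 9.8 | 27.7 | 11.9 | 0.2 |
| birch | 8.00 | 52.5 | 9.5 | 27.9 | 11.7 | 0.6 |
| maple | 1.00 | 45.2 | 4.7 | 23.8 | 17.4 | 9.9 |
| maple | 2.50 | 54.2 | 8.7 | 22.9 | 14.2 | 0.7 |
| maple | 5.00 | 57.2 | 7.3 | 22.6 | 11.8 | 0 |
| maple | 8.00 | 59.8 | 9.0 | 21.1 | 10.5 | 1.0 |
| maple | 10.0 | 62.2 | 7.7 | 20.3 | 9.6 | 0 |
| maple | 15.0 | 66.4 | 6.8 | 19.0 | 8.4 | 0.2 |

(each reading ± 0.5 percentage points)

- a species is counted by the substrate in it: one side product counts as two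
- a reading or a percentage of target counts all its forms, free or not

1. the species that holds most of what was charged as substrate, at 20 h (intermediate B / side product / target / intermediate A / substrate)
2. the largest share itself, whichever of these holds it, in percent of the substrate charged

The bend is easiest to follow in the pool, the part of the charge not yet in side product. A pool lost by second-order kinetics has a reciprocal that climbs in a straight line, with a slope proportional to the charge. Call that slope, the rise per hour of one over the pool fraction, the drain rate. Birch's own readings from 3.00 h to 8.00 h give a drain rate of 0.0437 h⁻¹.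

Maple offers a second way, from a different run. Its readings from 5.00 h to 15.0 h give 0.0640 h⁻¹, which is 1.46 times birch's slope, while its charge is 1.50 times birch's. Scaled down by the charges, maple predicts 0.0426 h⁻¹ for birch, so the two ways agree and the rule can be trusted.

Birch's pool stood at 47.5% at 8.00 h. Carried forward to 20 h, the first slope puts side product at 62.0% and the second at 61.8%. Side product then holds more than the whole remaining pool of 38.0%, however that pool is divided.

The forecast names side product at 60.5%, lower than this reckoning, though it too scales by the charge and holds that “birch should run about 1.5 times slower” than maple.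

The flask gives side product at 62.7%, which is 0.70 percentage points above the first reckoning.

    substrate ⇌ intermediate A (K = 7.50, k = 1.80 × 10⁻⁴ s⁻¹)
    substrate ⇌ target (K = 44.0, k = 3.80 × 10⁻⁴ s⁻¹)
    partner + intermediate A ⇌ intermediate B (K = 2.80 L mol⁻¹, k = 4.10 × 10⁻⁴ L mol⁻¹ s⁻¹)
    crystals ⇌ target, rate k4*(cs4 - [target]) while solid is left; crystals form when [target] > cs4 (solubility = 0.240 M, k = 0.00400 s⁻¹)
    substrate + target → side product (k = 0.00280 L mol⁻¹ s⁻¹)

Side product arises from substrate with target, and at 20.0 h substrate stands at 0.516% beside target at 22.3%. The neighbour flask is the same recipe read at 12 h. Carrying the drain rate of 0.0437 h⁻¹ forward from birch's pool at 8.00 h gives 56.1% side product for that time, and that neighbour flask holds 56.4%.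

The data come from a simulation on assumed constants, noise included.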